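**Retrosynthetic overview**

1. The target follows from global O-deprotection of a 5,5'-di-O-methyl, tri-O-benzyl biflavanone. Both pyranone rings (rings C) of that compound are made in one operation from a 3,3'-bi(2,3-dihydrobenzofuran)-3,3'-dicarbaldehyde: in each half the furan ring (O1, C2, C3 and the two ring-fusion carbons) takes up the formyl carbon between C3 and the aromatic carbon and becomes the six-membered ring.
2. The enabling feature is ring A: its carbon C4a sits between the O1-bearing C8a and the oxygenated C5 and is para to the oxygenated C7, so this ipso carbon bridges readily to an activated formyl carbon (the future C4). The aldehyde oxidation level supplies exactly the hydrogen that C3 needs, and O1 and C2 are bystanders, so the C2 configuration is carried through.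
3. The bond between the two C3 atoms, a union of two α-carbons of like polarity, is made before the ring expansion by oxidative coupling of two ester enolates of 2-aryl-2,3-dihydrobenzofuran-3-carboxylates, which cannot ring-open as flavanone enolates do.
4. Each dihydrobenzofuran ester comes from an enantioselective rhodium-carbene insertion into the benzylic C–H bond of an aryl diazoacetate (this sets both C2 centres), built from one commercial acetophenone and two benzyl chlorides.
5. Ring order: rings A and B are bought; the two furan rings are closed first; both pyranone rings then arise together by ring expansion, with the two C3 centres ending trans to the C2 aryl groups.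

Key step: step 13

Rh2(PTTL)4 (dirhodium tetrakis[N-phthaloyl-tert-leucinate]) is used as the antipode that gives the (2S)-configured insertion products of steps 5 and 9.

**Route**

Step 1
Reactants: 1 1-(2,4-dihydroxy-6-methoxyphenyl)ethan-1-one
Product: 2 1-[4-(benzyloxy)-2-hydroxy-6-methoxyphenyl]ethan-1-one
Conditions: BnBr (1.05 equiv), K2CO3, acetone, reflux
Reagents that add atoms: benzyl bromide BrCc1ccccc1
Why: Williamson ether synthesis, selective because the 4-OH is the more acidic, non-chelated phenol whereas the 2-OH is hydrogen-bonded to the ketone and stays free.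

Step 2
Reactants: 2 1-[4-(benzyloxy)-2-hydroxy-6-methoxyphenyl]ethan-1-one; 3 1-(chloromethyl)-4-methoxybenzene
Product: 4 1-{4-(benzyloxy)-2-methoxy-6-[(4-methoxybenzyl)oxy]phenyl}ethan-1-one
Conditions: K2CO3, NaI (cat.), DMF, 60 °C
Reagents that add atoms: none
Why: Williamson ether synthesis of the chelated phenol under more forcing conditions (polar aprotic solvent, iodide catalysis), which installs the CH2 group that becomes C2 together with the 4-methoxyphenyl ring.

Step 3
Reactants: 4 1-{4-(benzyloxy)-2-methoxy-6-[(4-methoxybenzyl)oxy]phenyl}ethan-1-one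
Product: 6 methyl 2-{4-(benzyloxy)-2-methoxy-6-[(4-methoxybenzyl)oxy]phenyl}-2-oxoacetate, via keto acid 5 (not isolated)
Conditions: SeO2, pyridine, 100 °C; filter, evaporate; then MeI, K2CO3, DMF, rt
Reagents that add atoms: selenium dioxide O=[Se]=O; iodomethane CI
Why: Riley oxidation of the aryl methyl ketone to the aryl glyoxylic acid in pyridine followed by carboxylate O-methylation, both tolerant of the benzylic ethers.

Step 4
Reactants: 6 methyl 2-{4-(benzyloxy)-2-methoxy-6-[(4-methoxybenzyl)oxy]phenyl}-2-oxoacetate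
Product: 8 methyl 2-{4-(benzyloxy)-2-methoxy-6-[(4-methoxybenzyl)oxy]phenyl}-2-diazoacetate, via tosylhydrazone 7 (not isolated)
Conditions: TsNHNH2, MeOH, 60 °C; evaporate; then DBU, CH2Cl2, 0 °C → rt
Reagents that add atoms: 4-methylbenzenesulfonohydrazide Cc1ccc(cc1)S(=O)(=O)NN
Why: Condensation to the α-keto ester tosylhydrazone and base-induced loss of sulfinate (Bamford–Stevens reaction), the standard entry to aryl diazoacetates.

Step 5
Reactants: 8 methyl 2-{4-(benzyloxy)-2-methoxy-6-[(4-methoxybenzyl)oxy]phenyl}-2-diazoacetate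
Product: 9 methyl (2S,3R)-6-(benzyloxy)-4-methoxy-2-(4-methoxyphenyl)-2,3-dihydro-1-benzofuran-3-carboxylate (2,3-cis)
Conditions: Rh2(PTTL)4 (1 mol %, antipode that leads to the (2S) product), toluene, –60 °C
Reagents that add atoms: none
Why: Intramolecular 1,5 C–H insertion of a donor/acceptor rhodium carbene into the benzylic ether C–H bond, which is activated by oxygen and by the 4-methoxyphenyl group and should therefore be preferred over the methoxy C–H bonds; the chiral carboxylate ligands set C2 (S), and the cis C3 centre is erased in step 10.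

Step 6
Reactants: 2 1-[4-(benzyloxy)-2-hydroxy-6-methoxyphenyl]ethan-1-one; 10 1-(benzyloxy)-4-(chloromethyl)benzene
Product: 11 1-{4-(benzyloxy)-2-{[4-(benzyloxy)benzyl]oxy}-6-methoxyphenyl}ethan-1-one
Conditions: K2CO3, NaI (cat.), DMF, 60 °C
Reagents that add atoms: none
Why: Williamson ether synthesis as in step 2, here bringing in the ring that becomes the 4-hydroxyphenyl group in benzyl-protected form.

Step 7
Reactants: 11 1-{4-(benzyloxy)-2-{[4-(benzyloxy)benzyl]oxy}-6-methoxyphenyl}ethan-1-one
Product: 13 methyl 2-{4-(benzyloxy)-2-{[4-(benzyloxy)benzyl]oxy}-6-methoxyphenyl}-2-oxoacetate, via keto acid 12 (not isolated)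
Conditions: SeO2, pyridine, 100 °C; filter, evaporate; then MeI, K2CO3, DMF, rt
Reagents that add atoms: selenium dioxide O=[Se]=O; iodomethane CI
Why: Riley oxidation and O-methylation as in step 3.

Step 8
Reactants: 13 methyl 2-{4-(benzyloxy)-2-{[4-(benzyloxy)benzyl]oxy}-6-methoxyphenyl}-2-oxoacetate
Product: 15 methyl 2-{4-(benzyloxy)-2-{[4-(benzyloxy)benzyl]oxy}-6-methoxyphenyl}-2-diazoacetate, via tosylhydrazone 14 (not isolated)
Conditions: TsNHNH2, MeOH, 60 °C; evaporate; then DBU, CH2Cl2, 0 °C → rt
Reagents that add atoms: 4-methylbenzenesulfonohydrazide Cc1ccc(cc1)S(=O)(=O)NN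
Why: Tosylhydrazone formation and Bamford–Stevens reaction as in step 4.

Step 9
Reactants: 15 methyl 2-{4-(benzyloxy)-2-{[4-(benzyloxy)benzyl]oxy}-6-methoxyphenyl}-2-diazoacetate
Product: 16 methyl (2S,3R)-6-(benzyloxy)-2-[4-(benzyloxy)phenyl]-4-methoxy-2,3-dihydro-1-benzofuran-3-carboxylate (2,3-cis)
Conditions: Rh2(PTTL)4 (1 mol %, antipode that leads to the (2S) product), toluene, –60 °C
Reagents that add atoms: none
Why: Enantioselective intramolecular rhodium-carbene C–H insertion as in step 5, the catalyst setting C2 (S).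

Step 10
Reactants: 9 dihydrobenzofuran ester of the 4-methoxyphenyl series; 16 dihydrobenzofuran ester of the 4-benzyloxyphenyl series
Product: 19 dimethyl (2R,2'R,3S,3'S)-6,6'-bis(benzyloxy)-2'-[4-(benzyloxy)phenyl]-4,4'-dimethoxy-2-(4-methoxyphenyl)-2H,2'H-[3,3'-bi-1-benzofuran]-3,3'-dicarboxylate, via lithium enolate 17 (not isolated), via lithium enolate 18 (not isolated)
Conditions: 9 and 16 (1:1), LiN(iPr)2 (2.1 equiv), THF, –78 °C; then CuBr2 (2.2 equiv), –78 → –40 °C
Reagents that add atoms: none
Why: Oxidative coupling of ester enolates with CuBr2, a union of two like-polarity α-carbons in which each planar benzylic enolate should react on the face anti to its C2 aryl group; C2 is not epimerised because β-elimination of the phenoxide would be the reverse of a 5-endo-trig closure, and the cross-coupled diester has to be separated from the two symmetrical homo-dimers that form alongside.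

Step 11
Reactants: 19 cross-coupled bis(dihydrobenzofuran) diester
Product: 20 [(2R,2'R,3S,3'S)-6,6'-bis(benzyloxy)-2'-[4-(benzyloxy)phenyl]-4,4'-dimethoxy-2-(4-methoxyphenyl)-2H,2'H-[3,3'-bi-1-benzofuran]-3,3'-diyl]dimethanol
Conditions: LiAlH4, THF, 0 → 40 °C; then H2O, aq NaOH
Reagents that add atoms: none
Why: Hydride reduction of both hindered methyl esters to the neopentyl-type primary alcohols, with all aryl, benzyl and cyclic benzylic ethers inert to LiAlH4.

Step 12
Reactants: 20 bis(dihydrobenzofuran) diol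
Product: 21 (2R,2'R,3S,3'S)-6,6'-bis(benzyloxy)-2'-[4-(benzyloxy)phenyl]-4,4'-dimethoxy-2-(4-methoxyphenyl)-2H,2'H-[3,3'-bi-1-benzofuran]-3,3'-dicarbaldehyde
Conditions: (COCl)2, DMSO, CH2Cl2, –78 °C; then Et3N, –78 → 0 °C
Reagents that add atoms: none
Why: Swern oxidation, in which both hydroxyl groups are activated before base is added so that lactol and lactone formation from the 1,4-diol is avoided, and the α-quaternary aldehydes can neither enolise nor epimerise.

Step 13
Reactants: 21 bis(dihydrobenzofuran) dialdehyde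
Product: 23 (2S,2'S,3R,3'R)-7,7'-bis(benzyloxy)-2'-[4-(benzyloxy)phenyl]-5,5'-dimethoxy-2-(4-methoxyphenyl)-[3,3'-bichromane]-4,4'-dione, via keto aldehyde 22 (not isolated)
Conditions: BF3·OEt2 (3 equiv), CH2Cl2, –78 → –20 °C; then aq NaHCO3
Reagents that add atoms: none
Why: Proposed new method: BF3 activates each formyl group, the ipso carbon C3a of the adjacent electron-rich ring (flanked by the ring oxygen and the methoxy group, para to the benzyloxy group) bridges to the formyl carbon through a spiro-cyclopropane arenium (phenonium) ion, and the C3–C3a bond then breaks while the former formyl hydrogen shifts to C3, so that the formyl carbon ends as the aryl ketone C4 of a chroman-4-one; the second half follows the same course. The closest known reaction type is the acid-promoted aldehyde–ketone rearrangement of α-aryl aldehydes (triphenylacetaldehyde to benzhydryl phenyl ketone), together with phenonium-mediated ring enlargement of 1-indanylmethyl cations. Each pyranone ring arises by ring enlargement (3-exo ipso attack followed by opening of the three-membered ring), not by a cyclisation onto oxygen, so the O1–C2 bonds and the C2 and C2' centres set in steps 5 and 9 are untouched. The new C3 and C3' centres are set by delivery of the hydrogen anti to the departing aryl group (inversion at C3), which places the inter-unit bond trans to the C2 aryl group; should any 2,3-cis isomer form, acid-mediated enolisation in the same flask should funnel it to the diequatorial trans,trans isomer, the only such isomer compatible with the fixed 2S,2'S centres. The step needs aryl migration to win over migration of C2 or of the neighbouring quaternary carbon: the exocyclic C3–CHO bond is aligned with the π-system of the trioxygenated ring whereas the C3–C2 bond lies in its nodal plane, and the neighbouring carbon is deactivated by its own BF3-bound carbonyl group. Low temperature is used so that the 4-alkoxybenzylic C2–O1 bonds do not ionise.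

Step 14
Reactants: 23 protected biflavanone
Product: 24 (2S,2'S,3R,3'R)-5,5',7,7'-tetrahydroxy-2'-(4-hydroxyphenyl)-2-(4-methoxyphenyl)-[3,3'-bichromane]-4,4'-dione
Conditions: BCl3 (excess), C6HMe5, CH2Cl2, –78 → 0 °C; then MeOH, H2O
Reagents that add atoms: none
Why: Lewis-acid ether cleavage in which BCl3 with pentamethylbenzene as benzyl-cation trap removes the three benzyl ethers at low temperature and, on warming, the two methyl ethers chelated to the C4 and C4' carbonyl groups, whereas the non-chelated anisole-type methyl ether should survive and the non-basic medium leaves the four stereocentres untouched.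

**Compound list**

1 | 1-(2,4-dihydroxy-6-methoxyphenyl)ethan-1-one | CC(=O)c1c(O)cc(O)cc1OC | starting material
2 | 1-[4-(benzyloxy)-2-hydroxy-6-methoxyphenyl]ethan-1-one | CC(=O)c1c(O)cc(OCc2ccccc2)cc1OC | intermediate
3 | 1-(chloromethyl)-4-methoxybenzene | COc1ccc(CCl)cc1 | starting material
4 | 1-{4-(benzyloxy)-2-methoxy-6-[(4-methoxybenzyl)oxy]phenyl}ethan-1-one | CC(=O)c1c(OCc2ccc(OC)cc2)cc(OCc2ccccc2)cc1OC | intermediate
5 | 2-{4-(benzyloxy)-2-methoxy-6-[(4-methoxybenzyl)oxy]phenyl}-2-oxoacetic acid | OC(=O)C(=O)c1c(OCc2ccc(OC)cc2)cc(OCc2ccccc2)cc1OC | intermediate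
6 | methyl 2-{4-(benzyloxy)-2-methoxy-6-[(4-methoxybenzyl)oxy]phenyl}-2-oxoacetate | COC(=O)C(=O)c1c(OCc2ccc(OC)cc2)cc(OCc2ccccc2)cc1OC | intermediate
7 | methyl 2-{4-(benzyloxy)-2-methoxy-6-[(4-methoxybenzyl)oxy]phenyl}-2-(tosylhydrazono)acetate | COC(=O)C(=NNS(=O)(=O)c1ccc(C)cc1)c1c(OCc2ccc(OC)cc2)cc(OCc2ccccc2)cc1OC | intermediate
8 | methyl 2-{4-(benzyloxy)-2-methoxy-6-[(4-methoxybenzyl)oxy]phenyl}-2-diazoacetate | COC(=O)C(=[N+]=[N-])c1c(OCc2ccc(OC)cc2)cc(OCc2ccccc2)cc1OC | intermediate
9 | methyl (2S,3R)-6-(benzyloxy)-4-methoxy-2-(4-methoxyphenyl)-2,3-dihydro-1-benzofuran-3-carboxylate (cis) | COC(=O)[C@H]1[C@@H](c2ccc(OC)cc2)Oc2cc(OCc3ccccc3)cc(OC)c21 | intermediate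
10 | 1-(benzyloxy)-4-(chloromethyl)benzene | ClCc1ccc(OCc2ccccc2)cc1 | starting material
11 | 1-{4-(benzyloxy)-2-{[4-(benzyloxy)benzyl]oxy}-6-methoxyphenyl}ethan-1-one | CC(=O)c1c(OCc2ccc(OCc3ccccc3)cc2)cc(OCc2ccccc2)cc1OC | intermediate
12 | 2-{4-(benzyloxy)-2-{[4-(benzyloxy)benzyl]oxy}-6-methoxyphenyl}-2-oxoacetic acid | OC(=O)C(=O)c1c(OCc2ccc(OCc3ccccc3)cc2)cc(OCc2ccccc2)cc1OC | intermediate
13 | methyl 2-{4-(benzyloxy)-2-{[4-(benzyloxy)benzyl]oxy}-6-methoxyphenyl}-2-oxoacetate | COC(=O)C(=O)c1c(OCc2ccc(OCc3ccccc3)cc2)cc(OCc2ccccc2)cc1OC | intermediate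
14 | methyl 2-{4-(benzyloxy)-2-{[4-(benzyloxy)benzyl]oxy}-6-methoxyphenyl}-2-(tosylhydrazono)acetate | COC(=O)C(=NNS(=O)(=O)c1ccc(C)cc1)c1c(OCc2ccc(OCc3ccccc3)cc2)cc(OCc2ccccc2)cc1OC | intermediate
15 | methyl 2-{4-(benzyloxy)-2-{[4-(benzyloxy)benzyl]oxy}-6-methoxyphenyl}-2-diazoacetate | COC(=O)C(=[N+]=[N-])c1c(OCc2ccc(OCc3ccccc3)cc2)cc(OCc2ccccc2)cc1OC | intermediate
16 | methyl (2S,3R)-6-(benzyloxy)-2-[4-(benzyloxy)phenyl]-4-methoxy-2,3-dihydro-1-benzofuran-3-carboxylate (cis) | COC(=O)[C@H]1[C@@H](c2ccc(OCc3ccccc3)cc2)Oc2cc(OCc3ccccc3)cc(OC)c21 | intermediate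
17 | lithium enolate (O-lithio ketene acetal) of ester 9, C2 configuration unchanged | [Li]OC(OC)=C1c2c(OC)cc(OCc3ccccc3)cc2O[C@@H]1c1ccc(OC)cc1 | intermediate
18 | lithium enolate (O-lithio ketene acetal) of ester 16, C2 configuration unchanged | [Li]OC(OC)=C1c2c(OC)cc(OCc3ccccc3)cc2O[C@@H]1c1ccc(OCc2ccccc2)cc1 | intermediate
19 | dimethyl (2R,2'R,3S,3'S)-6,6'-bis(benzyloxy)-2'-[4-(benzyloxy)phenyl]-4,4'-dimethoxy-2-(4-methoxyphenyl)-2H,2'H-[3,3'-bi-1-benzofuran]-3,3'-dicarboxylate (central C–C bond trans to each C2 aryl group) | COC(=O)[C@@]1([C@]2(C(=O)OC)[C@@H](c3ccc(OCc4ccccc4)cc3)Oc3cc(OCc4ccccc4)cc(OC)c32)[C@@H](c2ccc(OC)cc2)Oc2cc(OCc3ccccc3)cc(OC)c21 | intermediate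
20 | [(2R,2'R,3S,3'S)-6,6'-bis(benzyloxy)-2'-[4-(benzyloxy)phenyl]-4,4'-dimethoxy-2-(4-methoxyphenyl)-2H,2'H-[3,3'-bi-1-benzofuran]-3,3'-diyl]dimethanol | OC[C@@]1([C@]2(CO)[C@@H](c3ccc(OCc4ccccc4)cc3)Oc3cc(OCc4ccccc4)cc(OC)c32)[C@@H](c2ccc(OC)cc2)Oc2cc(OCc3ccccc3)cc(OC)c21 | intermediate
21 | (2R,2'R,3S,3'S)-6,6'-bis(benzyloxy)-2'-[4-(benzyloxy)phenyl]-4,4'-dimethoxy-2-(4-methoxyphenyl)-2H,2'H-[3,3'-bi-1-benzofuran]-3,3'-dicarbaldehyde | O=C[C@@]1([C@]2(C=O)[C@@H](c3ccc(OCc4ccccc4)cc3)Oc3cc(OCc4ccccc4)cc(OC)c32)[C@@H](c2ccc(OC)cc2)Oc2cc(OCc3ccccc3)cc(OC)c21 | intermediate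
22 | (2R,3R)-6-(benzyloxy)-2-[4-(benzyloxy)phenyl]-3-[(2S,3R)-7-(benzyloxy)-5-methoxy-2-(4-methoxyphenyl)-4-oxochroman-3-yl]-4-methoxy-2,3-dihydro-1-benzofuran-3-carbaldehyde (one half ring-expanded; shown with the 4-methoxyphenyl half first, the order is immaterial) | COc1ccc([C@H]2Oc3cc(OCc4ccccc4)cc(OC)c3C(=O)[C@@H]2[C@]2(C=O)[C@@H](c3ccc(OCc4ccccc4)cc3)Oc3cc(OCc4ccccc4)cc(OC)c32)cc1 | intermediate
23 | (2S,2'S,3R,3'R)-7,7'-bis(benzyloxy)-2'-[4-(benzyloxy)phenyl]-5,5'-dimethoxy-2-(4-methoxyphenyl)-[3,3'-bichromane]-4,4'-dione (both rings 2,3-trans) | COc1ccc([C@H]2Oc3cc(OCc4ccccc4)cc(OC)c3C(=O)[C@@H]2[C@H]2C(=O)c3c(OC)cc(OCc4ccccc4)cc3O[C@@H]2c2ccc(OCc3ccccc3)cc2)cc1 | intermediate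
24 | (2S,2'S,3R,3'R)-5,5',7,7'-tetrahydroxy-2'-(4-hydroxyphenyl)-2-(4-methoxyphenyl)-[3,3'-bichromane]-4,4'-dione (CNP0196568.1) | COc1ccc([C@H]2Oc3cc(O)cc(O)c3C(=O)[C@@H]2[C@H]2C(=O)c3c(O)cc(O)cc3O[C@@H]2c2ccc(O)cc2)cc1 | target

**Step count and risks**

Total step count: 14. Longest linear sequence: 10 steps (steps 1–5 and 10–14; the branch through steps 6–9 is of equal length).

Steps most likely to fail:

1. Step 13 (proposed new method). What may go wrong: migration of the wrong substituent (C2 or the neighbouring quaternary carbon) to the activated formyl carbon; heterolysis of the crowded central C–C bond followed by loss of the C2 hydrogen, which would aromatise the halves to benzofurans; or ionisation of the benzylic C2–O1 bonds with loss of the C2 configuration. The fallback uses known chemistry and gives up the ring expansion; it sets out from compound 2 and comes back to the route at compound 23. Compound 2 is condensed with N,N-dimethylformamide dimethyl acetal and cyclised with acid to the chromone 7-(benzyloxy)-5-methoxy-4H-chromen-4-one F1. Enantioselective conjugate addition of (4-methoxyphenyl)boronic acid and, separately, of [4-(benzyloxy)phenyl]boronic acid (Pd(OCOCF3)2 with a chiral pyridine–oxazoline ligand of the enantiomeric series that gives 2S) should give the flavanones (2S)-7-(benzyloxy)-5-methoxy-2-(4-methoxyphenyl)chroman-4-one F2 and (2S)-7-(benzyloxy)-2-[4-(benzyloxy)phenyl]-5-methoxychroman-4-one F3. Low-temperature enolisation (LiN(SiMe3)2, –78 °C) and stepwise O-silylation with Me2SiCl2 would then give the unsymmetrical dimethylsilyl bis-enol ether of the two flavanones F4. Intramolecular oxidative coupling of F4 with (NH4)2Ce(NO3)6 and NaHCO3 in MeCN at –20 °C, each enol ether reacting anti to its C2 aryl group, should return the route to 23.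

2. Step 10. What may go wrong: statistical pairing of the two enolates, and disproportionation of the hindered C3 radicals (hydrogen loss from C2, giving aromatic benzofurans) in place of C–C bond formation. The fallback makes the union intramolecular through a temporary silicon tether; it sets out from compounds 9 and 16 and comes back at compound 19. The lithium enolate of 9 is O-silylated with an excess of Me2SiCl2, the excess is removed, and the lithium enolate of 16 is added, which should give the unsymmetrical dimethylsilyl bis(ketene acetal) of the two esters F5. Oxidation with (NH4)2Ce(NO3)6 (or Cu(OSO2CF3)2) would couple the two ketene-acetal carbons within the tethered array, so that only the cross-coupled product can form, and aqueous work-up releases the tether and returns 19. If steric congestion rather than pairing is the problem, the fallback given for step 13 applies instead.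

3. Step 14. What may go wrong: Lewis-acid-induced opening of the pyranone rings with epimerisation at C2, or loss of the 4'-methyl ether during the slower cleavage of the chelated 5-methyl ethers. The fallback separates the two deprotection events; it sets out from compound 23 and comes back at compound 24. Hydrogenolysis (H2, Pd/C, EtOAc–MeOH) removes the three benzyl groups under neutral conditions and should give the triphenol (2S,2'S,3R,3'R)-7,7'-dihydroxy-2'-(4-hydroxyphenyl)-5,5'-dimethoxy-2-(4-methoxyphenyl)-[3,3'-bichromane]-4,4'-dione F6. The two chelated 5-methyl ethers are then cleaved selectively with MgI2 etherate (chelation-controlled), giving 24.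

**Further compounds**

F1 | step 13 | 7-(benzyloxy)-5-methoxy-4H-chromen-4-one | COc1cc(OCc2ccccc2)cc2occc(=O)c12
F2 | step 13 | (2S)-7-(benzyloxy)-5-methoxy-2-(4-methoxyphenyl)chroman-4-one | O=C1C[C@@H](c2ccc(OC)cc2)Oc2cc(OCc3ccccc3)cc(OC)c12
F3 | step 13 | (2S)-7-(benzyloxy)-2-[4-(benzyloxy)phenyl]-5-methoxychroman-4-one | O=C1C[C@@H](c2ccc(OCc3ccccc3)cc2)Oc2cc(OCc3ccccc3)cc(OC)c12
F4 | step 13 | unsymmetrical dimethylsilyl bis-enol ether of flavanones F2 and F3 (C2 configurations unchanged) | C[Si](C)(OC1=C[C@@H](c2ccc(OC)cc2)Oc2cc(OCc3ccccc3)cc(OC)c12)OC1=C[C@@H](c2ccc(OCc3ccccc3)cc2)Oc2cc(OCc3ccccc3)cc(OC)c12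
F5 | step 10 | unsymmetrical dimethylsilyl bis(ketene acetal) of esters 9 and 16 (C2 configurations unchanged) | C[Si](C)(OC(OC)=C1c2c(OC)cc(OCc3ccccc3)cc2O[C@@H]1c1ccc(OC)cc1)OC(OC)=C1c2c(OC)cc(OCc3ccccc3)cc2O[C@@H]1c1ccc(OCc2ccccc2)cc1
F6 | step 14 | (2S,2'S,3R,3'R)-7,7'-dihydroxy-2'-(4-hydroxyphenyl)-5,5'-dimethoxy-2-(4-methoxyphenyl)-[3,3'-bichromane]-4,4'-dione | COc1ccc([C@H]2Oc3cc(O)cc(OC)c3C(=O)[C@@H]2[C@H]2C(=O)c3c(OC)cc(O)cc3O[C@@H]2c2ccc(O)cc2)cc1
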